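(The constants come from no measurement, and the outcome is calculated.)

**The task.** I start with the easy step: Z turns into J and back, J takes up L to give L.J, and L.J can fall apart again.

    Z ⇌ J (K1 = 0.49, k1 = 0.13 h⁻¹)
    L + J ⇌ L.J (K2 = 380 M⁻¹, k2 = 30 M⁻¹ h⁻¹)

Z 43 mM (in portions, 4); L 1.20 equiv; time 8.0 d; the portions of Z follow each other after 10 min, the first at the start

1. why nothing more happens at 8.0 d, or that something still does (all of Z has reacted / it is still moving / forward and back rates have come level / L has run out first)
2. part of the Z gone at 8.0 d
3. the L.J standing at 8.0 d, as a percentage of the Z charged
4. the J standing at 8.0 d, as a percentage of the Z charged
5. amount of L.J if the flask were left three thousand times as long, in percent of the Z charged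

- the reaction counts as stopped when no species that holds the Z changes by six tenths of a point or more over the second half of the time
- run time (flask): 8.0 d

**First clock.** Z and J settle between themselves with a relaxation half-life of 0.0731 d. The flask has 8.0 d, which is far longer. So Z and J have time to settle, but this clock says nothing about L.J.

**The objection.** J also leaves by taking up L, with a half-life of 0.45 h by the forward rate alone at the charged amounts. That is quick, but L.J falls apart on its own clock. Its back constant is the rate constant of the second step over its equilibrium constant, 0.0789 h⁻¹, and no concentration enters it. That gives a half-life of 8.78 h, the slowest clock I have.

**The count.** I divide the time by that clock and get 21.9. I call this the half-life count: the time allowed over the slowest clock. I take each half-life to halve the distance left to balance.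

**Two doubts.** Z, J and L.J form a chain, and this chain may run slower than the one clock I counted. So I cut the count by a factor of 2: by my rule, 10.9 half-lives still leave 0.0511% of the distance. The portions worry me less, because the last one goes in after 30.0 min, which is shorter than the clock. L cannot run out first, because one L goes with one Z and its charge is larger than that of Z. I commit to a flask at balance (thermodynamic control). My hand stops there, since the amounts need the balance solved.

**The forecast.** It says forward and back rates have come level, with 81.2% of Z gone, 72% L.J, 9.2% J, and 72% L.J after the very long wait. Its ground: “The flask therefore sits at equilibrium”.

**The result.** The simulation gives forward and back rates have come level, with 81.2% of Z gone, 72.0% L.J and 9.19% J, and 72.0% L.J after the very long wait.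

**What it means.** In this flask the slowest clock of 8.78 h is far shorter than the 8.0 d allowed, a count of 21.9. L.J stands at 72.0% after 4.00 d and at 72.0% after 80.0 d, with 40.0% of the L left at that later time. The neighbour flask with 170 mM of Z has the same count of 21.9, since its clock holds no concentration. After 8.00 d that neighbour shows J over Z of 0.490, beside an equilibrium constant of the first step of 0.49, and L.J at 87.4%.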